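**Assumption:** (S)-3-methylpentanoic acid (4) and (R)-2-methylbutanoic acid (10) are bought as single enantiomers; the (S)-oxazaborolidinium catalyst is taken to give the (1R,2R,4R)-endo adduct, inferred from the known facial sense of this catalyst family with acrylates, and its antipode is used if the first run shows the opposite sense.

## Retrosynthetic overview

1. Target 11 ⇒ hydroxy acetate 9 + (R)-2-methylbutanoic acid 10 (C4 ester bond).
2. 9 ⇒ vinyl epoxide 8 + acetic acid (Pd(0) opening with net retention at C3; this tells O3 from O4 without protecting groups).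
3. 8 ⇒ dienyl ester 7 (epoxidation trans to the C5 ester).
4. 7 ⇒ oxanorbornene 3 + acid 4 (E1cB opening of the oxygen bridge, acylation of the released alkoxide).
5. 3 ⇒ furan 1 + methyl acrylate 2 (catalytic asymmetric dearomative Diels–Alder). Ring order: oxabicycle formed in step 1, bridge opened in step 2, epoxide formed in step 3 and opened in step 4.

## Route

Step 1
Reactants: 1 furan; 2 methyl acrylate
Product: 3 methyl (1R,2R,4R)-7-oxabicyclo[2.2.1]hept-5-ene-2-carboxylate (endo ester)
Conditions: (S)-o-tolyl-oxazaborolidinium triflimide [from (S)-α,α-diphenylprolinol, o-tolylboroxine, Tf2NH] (20 mol%), furan (6 equiv), CH2Cl2, −78 °C, 24 h; Et3N quench; cold chromatography to remove the exo isomer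
Reagents that add atoms: none
Why: Proposed new method: the protonated oxazaborolidine binds the acrylate carbonyl, one enantioface is screened by the neighbouring aryl group, and furan adds to the open face through the endo transition state in a LUMO-lowered Diels–Alder reaction that breaks the furan aromaticity and fixes the bridgehead carbon that becomes C5; the closest known reactions are the same cationic-oxazaborolidine-catalysed Diels–Alder of furan with 2,2,2-trifluoroethyl acrylate and the racemic BF3-promoted Diels–Alder of furan with methyl acrylate; the exo adduct carries the antipodal bridgeheads and must be removed because C2 becomes sp2 in step 2.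

Step 2
Reactants: 3 methyl (1R,2R,4R)-7-oxabicyclo[2.2.1]hept-5-ene-2-carboxylate; 4 (S)-3-methylpentanoic acid
Product: 7 methyl (5R)-5-{[(3S)-3-methylpentanoyl]oxy}cyclohexa-1,3-diene-1-carboxylate, via lithium dienyl alkoxide 5 (not isolated), via (S)-3-methylpentanoyl chloride 6 (not isolated)
Conditions: LiHMDS (1.0 equiv), THF, −78 °C, 30 min; then 6 [second flask: 4, (COCl)2, cat. DMF, CH2Cl2, 0 °C to rt, evaporated], −78 to −40 °C; pH 7 buffer, cold work-up
Reagents that add atoms: none
Why: E1cB β-elimination: the ester enolate at C2 expels the bridgehead oxygen at C1 to give the conjugated dienoate, the other bridgehead (future C5, R) is untouched, and its lithium alkoxide is O-acylated with retention; no excess base and a cold work-up avoid loss of the carboxylate to give methyl benzoate.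

Step 3
Reactants: 7 methyl (5R)-5-{[(3S)-3-methylpentanoyl]oxy}cyclohexa-1,3-diene-1-carboxylate
Product: 8 methyl (1R,5R,6S)-5-{[(3S)-3-methylpentanoyl]oxy}-7-oxabicyclo[4.1.0]hept-2-ene-3-carboxylate (epoxide trans to the C5 ester)
Conditions: mCPBA (1.1 equiv), Na2HPO4, CH2Cl2, 0 °C
Reagents that add atoms: mCPBA, OOC(=O)c1cccc(Cl)c1
Why: Prilezhaev epoxidation: the peracid attacks the electron-richer γ,δ-alkene (C3=C4) rather than the ester-bearing alkene, from the face opposite the C5 acyloxy group, which sets C3 and C4 relative to C5.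

Step 4
Reactants: 8 methyl (1R,5R,6S)-5-{[(3S)-3-methylpentanoyl]oxy}-7-oxabicyclo[4.1.0]hept-2-ene-3-carboxylate
Product: 9 methyl (3R,4S,5R)-3-acetoxy-4-hydroxy-5-{[(3S)-3-methylpentanoyl]oxy}cyclohex-1-ene-1-carboxylate
Conditions: Pd(PPh3)4 (5 mol%), AcOH (5 equiv), THF, 0 °C
Reagents that add atoms: acetic acid, CC(=O)O
Why: Tsuji–Trost opening of a vinyl epoxide: Pd(0) ionises the allylic C3–O bond with inversion and acetate attacks the π-allyl terminus C3 (remote from the ester, restoring the enoate) anti to palladium, so C3 is substituted with net retention and the acetate ends cis to the C4 hydroxyl; excess acetic acid protonates the C4 alkoxide before acyl migration.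

Step 5
Reactants: 9 methyl (3R,4S,5R)-3-acetoxy-4-hydroxy-5-{[(3S)-3-methylpentanoyl]oxy}cyclohex-1-ene-1-carboxylate; 10 (R)-2-methylbutanoic acid
Product: 11 methyl (3R,4S,5R)-3-acetoxy-4-{[(2R)-2-methylbutanoyl]oxy}-5-{[(3S)-3-methylpentanoyl]oxy}cyclohex-1-ene-1-carboxylate (CNP0188172.1)
Conditions: DIC (1.5 equiv), DMAP (0.1 equiv), CH2Cl2, 0 °C to rt
Reagents that add atoms: none
Why: Steglich esterification of the remaining secondary alcohol; no stereocentre is touched, and catalytic DMAP at 0 °C keeps O3→O4 acetyl migration and α-epimerisation of the 2-methylbutanoyl unit slow relative to acylation.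

## Compound list

1 | furan | c1ccoc1 | starting material
2 | methyl acrylate | C=CC(=O)OC | starting material
3 | methyl (1R,2R,4R)-7-oxabicyclo[2.2.1]hept-5-ene-2-carboxylate (endo) | O1[C@@H]2C[C@@H](C(=O)OC)[C@H]1C=C2 | intermediate
4 | (S)-3-methylpentanoic acid | CC[C@H](C)CC(=O)O | starting material
5 | lithium (1R)-5-(methoxycarbonyl)cyclohexa-2,4-dien-1-olate | [Li+].[O-][C@@H]1CC(C(=O)OC)=CC=C1 | intermediate (not isolated)
6 | (S)-3-methylpentanoyl chloride | CC[C@H](C)CC(=O)Cl | intermediate (not isolated)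
7 | methyl (5R)-5-{[(3S)-3-methylpentanoyl]oxy}cyclohexa-1,3-diene-1-carboxylate | CC[C@H](C)CC(=O)O[C@@H]1CC(C(=O)OC)=CC=C1 | intermediate
8 | methyl (1R,5R,6S)-5-{[(3S)-3-methylpentanoyl]oxy}-7-oxabicyclo[4.1.0]hept-2-ene-3-carboxylate | CC[C@H](C)CC(=O)O[C@@H]1CC(C(=O)OC)=C[C@H]2O[C@@H]12 | intermediate
9 | methyl (3R,4S,5R)-3-acetoxy-4-hydroxy-5-{[(3S)-3-methylpentanoyl]oxy}cyclohex-1-ene-1-carboxylate | CC[C@H](C)CC(=O)O[C@@H]1CC(C(=O)OC)=C[C@@H](OC(C)=O)[C@H]1O | intermediate
10 | (R)-2-methylbutanoic acid | CC[C@@H](C)C(=O)O | starting material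
11 | methyl (3R,4S,5R)-3-acetoxy-4-{[(2R)-2-methylbutanoyl]oxy}-5-{[(3S)-3-methylpentanoyl]oxy}cyclohex-1-ene-1-carboxylate | CC[C@H](C)CC(=O)O[C@@H]1CC(C(=O)OC)=C[C@@H](OC(C)=O)[C@H]1OC(=O)[C@H](C)CC | target

## Step count and risks

Total step count: 5 (acid chloride 6 is made and consumed within step 2).
Longest linear sequence: 5 steps (1 → 3 → 7 → 8 → 9 → 11).

**Step 1 (most likely to fail).** Methyl acrylate is a weaker dienophile than the activated acrylates used with this catalyst, so conversion, endo:exo ratio and ee are all uncertain. The fallback sets out from 1 and uses a two-point-binding dienophile instead. Furan and commercial 3-acryloyl-1,3-oxazolidin-2-one react with [Cu((R,R)-t-Bu-box)](SbF6)2 (5 mol%) in CH2Cl2 at −78 °C to give 3-{[(1R,2R,4R)-7-oxabicyclo[2.2.1]hept-5-en-2-yl]carbonyl}-1,3-oxazolidin-2-one F1, which is recrystallised free of the exo isomer. Sm(OTf)3-catalysed methanolysis (MeOH, 0 °C to rt) then removes the oxazolidinone and the route is rejoined at 3.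

**Step 3.** The acyloxy group may shield its face only moderately, and the vinyl epoxide is labile towards elimination. The fallback sets out from 7 and replaces epoxidation and Pd opening by osmylation. OsO4 (2 mol%) and NMO in acetone–water at 0 °C add anti to the allylic C5 oxygen and give methyl (3R,4R,5R)-3,4-dihydroxy-5-{[(3S)-3-methylpentanoyl]oxy}cyclohex-1-ene-1-carboxylate F2. Trimethyl orthoacetate with catalytic CSA in CH2Cl2 converts this diol into the cyclic orthoacetate methyl (3aR,7R,7aS)-2-methoxy-2-methyl-7-{[(3S)-3-methylpentanoyl]oxy}-3a,6,7,7a-tetrahydro-1,3-benzodioxole-5-carboxylate F3 (mixture at the orthoester carbon). Brief treatment with 80% aqueous acetic acid opens it to the ester on the pseudoaxial allylic oxygen, which is 9, where the route is rejoined.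

**Step 5.** The C4 hydroxyl is flanked by two esters and the acid is α-branched, so acylation may be slow enough for the cis acetate to migrate from O3 to O4. The fallback sets out from 8 and puts a non-migrating group on O3 first. Pd(PPh3)4 (5 mol%) with tris(4-methoxybenzyl) borate in THF opens the epoxide with the same net retention and gives methyl (3R,4S,5R)-4-hydroxy-3-[(4-methoxybenzyl)oxy]-5-{[(3S)-3-methylpentanoyl]oxy}cyclohex-1-ene-1-carboxylate F4. Esterification with 10 (DIC, DMAP) gives methyl (3R,4S,5R)-3-[(4-methoxybenzyl)oxy]-4-{[(2R)-2-methylbutanoyl]oxy}-5-{[(3S)-3-methylpentanoyl]oxy}cyclohex-1-ene-1-carboxylate F5. DDQ in CH2Cl2/pH 7 buffer frees the allylic alcohol methyl (3R,4R,5R)-3-hydroxy-4-{[(2R)-2-methylbutanoyl]oxy}-5-{[(3S)-3-methylpentanoyl]oxy}cyclohex-1-ene-1-carboxylate F6, and fast acetylation (Ac2O, pyridine, 0 °C) rejoins the route at 11.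

## Further compounds

F1 | step 1 | 3-{[(1R,2R,4R)-7-oxabicyclo[2.2.1]hept-5-en-2-yl]carbonyl}-1,3-oxazolidin-2-one | O1[C@@H]2C[C@@H](C(=O)N3CCOC3=O)[C@H]1C=C2
F2 | step 3 | methyl (3R,4R,5R)-3,4-dihydroxy-5-{[(3S)-3-methylpentanoyl]oxy}cyclohex-1-ene-1-carboxylate | CC[C@H](C)CC(=O)O[C@@H]1CC(C(=O)OC)=C[C@@H](O)[C@H]1O
F3 | step 3 | methyl (3aR,7R,7aS)-2-methoxy-2-methyl-7-{[(3S)-3-methylpentanoyl]oxy}-3a,6,7,7a-tetrahydro-1,3-benzodioxole-5-carboxylate (cyclic orthoacetate of F2) | CC[C@H](C)CC(=O)O[C@@H]1CC(C(=O)OC)=C[C@H]2OC(C)(OC)O[C@@H]12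
F4 | step 5 | methyl (3R,4S,5R)-4-hydroxy-3-[(4-methoxybenzyl)oxy]-5-{[(3S)-3-methylpentanoyl]oxy}cyclohex-1-ene-1-carboxylate | CC[C@H](C)CC(=O)O[C@@H]1CC(C(=O)OC)=C[C@@H](OCc2ccc(OC)cc2)[C@H]1O
F5 | step 5 | methyl (3R,4S,5R)-3-[(4-methoxybenzyl)oxy]-4-{[(2R)-2-methylbutanoyl]oxy}-5-{[(3S)-3-methylpentanoyl]oxy}cyclohex-1-ene-1-carboxylate | CC[C@H](C)CC(=O)O[C@@H]1CC(C(=O)OC)=C[C@@H](OCc2ccc(OC)cc2)[C@H]1OC(=O)[C@H](C)CC
F6 | step 5 | methyl (3R,4R,5R)-3-hydroxy-4-{[(2R)-2-methylbutanoyl]oxy}-5-{[(3S)-3-methylpentanoyl]oxy}cyclohex-1-ene-1-carboxylate | CC[C@H](C)CC(=O)O[C@@H]1CC(C(=O)OC)=C[C@@H](O)[C@H]1OC(=O)[C@H](C)CC
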